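## Retrosynthetic overview (fusicoccane numbering)

1. Alterbrassicicene C ⇐ its C8 ketone (hydride from the convex face). Ring A ⇐ aldol condensation C2→C3 of a C1/C3 1,6-diketone (last ring).
2. Ring B ⇐ the C2–C6 bond, the bond that closes the 5–11 bicycle to the 5–8–5 core in the presumed biosynthesis; here by Michael addition of the C1 methyl ketone enolate to C6.
3. Ether bridge ⇐ attack of the C10 tertiary hydroxyl on C6 (the presumed biosynthetic C10–OH → C6 conjugate addition); here onto a C6/C8 β-diketone with loss of water. C9–C10 ⇐ dianion aldol.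
4. Ring C ⇐ 2-methylcyclopentane-1,3-dione: C11 ethynylation (masked acetyl), dehydrogenation, desymmetrising Cu-catalysed isopropyl conjugate addition (source of absolute configuration).
5. Ring order: C (bought) → oxane (C6–O–C10) → B → A. The C3–C9 chain comes from 3-methylpentane-2,4-dione.

Assumption: locants are fusicoccane locants (C1 and C12 ketones, C2=C3, C16 = CH2OMe, C6/C10 ether carbons, C7-Me, C8-OH, C11-Me, C13=C14, iPr on C14), and the ligand antipode in step 5 is the one that gives 10 as drawn, found by screening both.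

## Route

Step 1
Reactants: 1 3-chloro-2-(chloromethyl)prop-1-ene
Product: 2 3-chloro-2-(methoxymethyl)prop-1-ene
Conditions: NaOMe (0.4 equiv), MeOH, 0 °C → 40 °C; distil (excess 1 recovered)
Reagents that add atoms: sodium methoxide, [Na+].[O-]C
Why: Williamson-type SN2 displacement of one allylic chloride, with excess dichloride suppressing the bis-ether.

Step 2
Reactants: 3 3-methylpentane-2,4-dione; 2 3-chloro-2-(methoxymethyl)prop-1-ene
Product: 5 7-(methoxymethyl)-3-methyloct-7-ene-2,4-dione, via dilithium dianion 4 (not isolated)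
Conditions: LiN(iPr)2 (2.1 equiv), THF, −78 → 0 °C; 2, 0 °C; 1 M HCl
Reagents that add atoms: none
Why: Hauser dianion alkylation, in which the terminal (less stabilised) carbanion of the 1,3-diketone dianion is alkylated by the allylic chloride; the 1,1-disubstituted alkene is the masked C3 ketone.

Step 3
Reactants: 6 2-methylcyclopentane-1,3-dione
Product: 7 2-ethynyl-2-methylcyclopentane-1,3-dione
Conditions: 1-[(trimethylsilyl)ethynyl]-1,2-benziodoxol-3(1H)-one (1.3 equiv), Bu4NF (1.3 equiv), THF, −78 °C → rt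
Reagents that add atoms: 1-[(trimethylsilyl)ethynyl]-1,2-benziodoxol-3(1H)-one, C[Si](C)(C)C#CI1OC(=O)c2ccccc12
Why: Electrophilic alkynylation of the stabilised dione enolate with an ethynylbenziodoxolone generated in situ builds the quaternary carbon (future C11), the ethynyl group being a small, non-electrophilic stand-in for the C1 acetyl group.

Step 4
Reactants: 7 2-ethynyl-2-methylcyclopentane-1,3-dione
Product: 8 2-ethynyl-2-methylcyclopent-4-ene-1,3-dione
Conditions: 2-iodoxybenzoic acid (IBX, 2.0 equiv), DMSO, 70 °C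
Reagents that add atoms: none
Why: IBX dehydrogenation of the only CH2–CH2 unit gives the symmetric ene-dione needed for desymmetrisation.

Step 5
Reactants: 8 2-ethynyl-2-methylcyclopent-4-ene-1,3-dione
Product: 10 (2S,5R)-2-ethynyl-2-methyl-5-(propan-2-yl)-3-[(trimethylsilyl)oxy]cyclopent-3-en-1-one, via isopropylzinc enolate 9 (not isolated)
Conditions: Cu(OTf)2 (2 mol%), BINOL-derived bis(1-phenylethyl)amine phosphoramidite (4 mol%), Zn(iPr)2 (1.5 equiv), toluene, −40 °C; then Me3SiOTf (1.6 equiv), −40 → 0 °C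
Reagents that add atoms: diisopropylzinc, CC(C)[Zn]C(C)C; trimethylsilyl trifluoromethanesulfonate, C[Si](C)(C)OS(=O)(=O)C(F)(F)F
Why: Copper-catalysed asymmetric conjugate addition of a dialkylzinc (a known desymmetrisation of 2,2-disubstituted cyclopent-4-ene-1,3-diones), in which the ligand selects one enantiotopic alkene carbon and isopropyl enters anti to the C-methyl group (ethynyl is the slimmer substituent), making the quaternary carbon S and the temporary isopropyl carbon R, while O-silylation of the zinc enolate leaves only the future C10 ketone free.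

Step 6
Reactants: 10 (2S,5R)-2-ethynyl-2-methyl-5-(propan-2-yl)-3-[(trimethylsilyl)oxy]cyclopent-3-en-1-one; 5 7-(methoxymethyl)-3-methyloct-7-ene-2,4-dione
Product: 13 (1R,4S,5R)-1-ethynyl-7-[3-(methoxymethyl)but-3-en-1-yl]-1,8-dimethyl-4-(propan-2-yl)-6-oxaspiro[4.5]dec-7-ene-2,9-dione, via dilithium dianion 11 (not isolated), via silylated aldol adduct 12 (not isolated)
Conditions: 5 (2.2 equiv), LiN(iPr)2 (4.5 equiv), THF, −78 → 0 °C; 10, −78 °C; AcOH; then TsOH·H2O (20 mol%), CH2Cl2, rt (the excess dianion covers the acidic alkyne C–H)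
Reagents that add atoms: none
Why: Hauser dianion aldol addition through the terminal carbon to the only free ketone, from the face anti to the neighbouring isopropyl group (syn to methyl), sets the tertiary carbinol C10, and acid then cleaves the silyl enol ether and closes the oxane by addition of the C10 hydroxyl to the C6 carbonyl with loss of water (β-diketone to 2,3-dihydro-4H-pyran-4-one cyclodehydration), which installs the C6–O–C10 ether bridge.

Step 7
Reactants: 13 (1R,4S,5R)-1-ethynyl-7-[3-(methoxymethyl)but-3-en-1-yl]-1,8-dimethyl-4-(propan-2-yl)-6-oxaspiro[4.5]dec-7-ene-2,9-dione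
Product: 14 (1R,5R)-1-ethynyl-7-[3-(methoxymethyl)but-3-en-1-yl]-1,8-dimethyl-4-(propan-2-yl)-6-oxaspiro[4.5]deca-3,7-diene-2,9-dione
Conditions: IBX (1.5 equiv), DMSO, 65 °C
Reagents that add atoms: none
Why: IBX dehydrogenation can only occur at the C12 ketone (the pyranone ketone has no β-hydrogen), giving the C13=C14 enone and erasing the temporary isopropyl stereocentre.

Step 8
Reactants: 14 (1R,5R)-1-ethynyl-7-[3-(methoxymethyl)but-3-en-1-yl]-1,8-dimethyl-4-(propan-2-yl)-6-oxaspiro[4.5]deca-3,7-diene-2,9-dione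
Product: 15 (1S,5R)-1-acetyl-7-[3-(methoxymethyl)but-3-en-1-yl]-1,8-dimethyl-4-(propan-2-yl)-6-oxaspiro[4.5]deca-3,7-diene-2,9-dione
Conditions: Au(PPh3)NTf2 (5 mol%), H2O/1,4-dioxane 1:4, 60 °C
Reagents that add atoms: water, O
Why: Gold-catalysed Markovnikov hydration of the terminal alkyne unmasks the C1 methyl ketone, with the large excess of water outcompeting any reaction with the electron-poor alkenes.

Step 9
Reactants: 15 (1S,5R)-1-acetyl-7-[3-(methoxymethyl)but-3-en-1-yl]-1,8-dimethyl-4-(propan-2-yl)-6-oxaspiro[4.5]deca-3,7-diene-2,9-dione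
Product: 17 (1R,5S,8S,9R)-8-[3-(methoxymethyl)but-3-en-1-yl]-5,9-dimethyl-2-(propan-2-yl)-12-oxatricyclo[6.3.1.0(1,5)]dodec-2-ene-4,6,10-trione, via potassium enolate 16 (not isolated)
Conditions: KN(SiMe3)2 (1.1 equiv), THF, −78 → −20 °C; AcOH, −78 °C
Reagents that add atoms: none
Why: Intramolecular Michael addition (6-exo-trig) of the methyl ketone enolate to C6 of the dihydropyranone forms the C2–C6 bond and so closes the eight-membered ring B as a 9-oxabicyclo[3.3.1]nonane; the short C11–C1–C2 tether reaches only one face of C6, so the ether-bearing quaternary centre forms with the bridge cis, and protonation of the product enolate at C7 from the convex face (anti to the C1 bridge) places the C7 methyl equatorial as in the target.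

Step 10
Reactants: 17 (1R,5S,8S,9R)-8-[3-(methoxymethyl)but-3-en-1-yl]-5,9-dimethyl-2-(propan-2-yl)-12-oxatricyclo[6.3.1.0(1,5)]dodec-2-ene-4,6,10-trione
Product: 19 (6R,7R,10R,11R)-6,10-epoxy-16-methoxyfusicocca-2,13-diene-1,8,12-trione, via tetraketone 18 (not isolated)
Conditions: O3, CH2Cl2, −78 °C (Sudan Red end point); Me2S; then TsOH·H2O (20 mol%), toluene, 4 Å sieves, 50 °C
Reagents that add atoms: ozone, [O-][O+]=O
Why: Ozonolysis is selective for the isolated 1,1-disubstituted alkene over the electron-poor enone, and the resulting C1/C3 1,6-diketone undergoes acid-catalysed intramolecular aldol condensation (C2 enol onto the unhindered, alkoxy-activated C3 ketone rather than C4 onto the neopentyl C1 ketone) to give ring A with the C2=C3 enone.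

Step 11
Reactants: 19 (6R,7R,10R,11R)-6,10-epoxy-16-methoxyfusicocca-2,13-diene-1,8,12-trione
Product: 20 alterbrassicicene C, (6R,7S,8S,10R,11R)-6,10-epoxy-8-hydroxy-16-methoxyfusicocca-2,13-diene-1,12-dione
Conditions: NaBH4 (1.0 equiv), CH2Cl2/MeOH 1:1, −78 °C; AcOH quench at −78 °C
Reagents that add atoms: none
Why: Chemoselective borohydride reduction of the saturated ketone beside two hindered enones at low temperature, with hydride delivered from the convex face of the oxane ring (anti to the C1–C2 bridge), gives the endo (8S) alcohol.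

## Compound list

1 | 3-chloro-2-(chloromethyl)prop-1-ene | C=C(CCl)CCl | starting material
2 | 3-chloro-2-(methoxymethyl)prop-1-ene | COCC(=C)CCl | intermediate
3 | 3-methylpentane-2,4-dione | CC(=O)C(C)C(C)=O | starting material
4 | dilithium 3-methylpenta-1,3-diene-2,4-diolate (dianion of 3) | C=C(O[Li])C(C)=C(C)O[Li] | intermediate (not isolated)
5 | 7-(methoxymethyl)-3-methyloct-7-ene-2,4-dione | CC(=O)C(C)C(=O)CCC(=C)COC | intermediate
6 | 2-methylcyclopentane-1,3-dione | CC1C(=O)CCC1=O | starting material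
7 | 2-ethynyl-2-methylcyclopentane-1,3-dione | CC1(C#C)C(=O)CCC1=O | intermediate
8 | 2-ethynyl-2-methylcyclopent-4-ene-1,3-dione | CC1(C#C)C(=O)C=CC1=O | intermediate
9 | isopropylzinc enolate, (2S,5R)-2-ethynyl-2-methyl-5-(propan-2-yl)-3-[(propan-2-ylzincio)oxy]cyclopent-3-en-1-one | C#C[C@@]1(C)C(O[Zn]C(C)C)=C[C@@H](C(C)C)C1=O | intermediate (not isolated)
10 | (2S,5R)-2-ethynyl-2-methyl-5-(propan-2-yl)-3-[(trimethylsilyl)oxy]cyclopent-3-en-1-one | C#C[C@@]1(C)C(O[Si](C)(C)C)=C[C@@H](C(C)C)C1=O | intermediate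
11 | dilithium 7-(methoxymethyl)-3-methylocta-1,3,7-triene-2,4-diolate (dianion of 5) | C=C(O[Li])C(C)=C(O[Li])CCC(=C)COC | intermediate (not isolated)
12 | 1-[(1R,2R,5R)-2-ethynyl-1-hydroxy-2-methyl-5-(propan-2-yl)-3-[(trimethylsilyl)oxy]cyclopent-3-en-1-yl]-7-(methoxymethyl)-3-methyloct-7-ene-2,4-dione | C#C[C@@]1(C)C(O[Si](C)(C)C)=C[C@@H](C(C)C)[C@]1(O)CC(=O)C(C)C(=O)CCC(=C)COC | intermediate (not isolated)
13 | (1R,4S,5R)-1-ethynyl-7-[3-(methoxymethyl)but-3-en-1-yl]-1,8-dimethyl-4-(propan-2-yl)-6-oxaspiro[4.5]dec-7-ene-2,9-dione | C#C[C@@]1(C)C(=O)C[C@@H](C(C)C)[C@]12CC(=O)C(C)=C(CCC(=C)COC)O2 | intermediate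
14 | (1R,5R)-1-ethynyl-7-[3-(methoxymethyl)but-3-en-1-yl]-1,8-dimethyl-4-(propan-2-yl)-6-oxaspiro[4.5]deca-3,7-diene-2,9-dione | C#C[C@@]1(C)C(=O)C=C(C(C)C)[C@]12CC(=O)C(C)=C(CCC(=C)COC)O2 | intermediate
15 | (1S,5R)-1-acetyl-7-[3-(methoxymethyl)but-3-en-1-yl]-1,8-dimethyl-4-(propan-2-yl)-6-oxaspiro[4.5]deca-3,7-diene-2,9-dione | CC(=O)[C@@]1(C)C(=O)C=C(C(C)C)[C@]12CC(=O)C(C)=C(CCC(=C)COC)O2 | intermediate
16 | potassium enolate of 17 (C7=C8–OK) | C1C(=O)[C@@]2(C)C(=O)C=C(C(C)C)[C@]23CC([O-])=C(C)[C@@]1(CCC(=C)COC)O3.[K+] | intermediate (not isolated)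
17 | (1R,5S,8S,9R)-8-[3-(methoxymethyl)but-3-en-1-yl]-5,9-dimethyl-2-(propan-2-yl)-12-oxatricyclo[6.3.1.0(1,5)]dodec-2-ene-4,6,10-trione | C1C(=O)[C@@]2(C)C(=O)C=C(C(C)C)[C@]23CC(=O)[C@H](C)[C@@]1(CCC(=C)COC)O3 | intermediate
18 | (1R,5S,8S,9R)-8-(4-methoxy-3-oxobutyl)-5,9-dimethyl-2-(propan-2-yl)-12-oxatricyclo[6.3.1.0(1,5)]dodec-2-ene-4,6,10-trione | C1C(=O)[C@@]2(C)C(=O)C=C(C(C)C)[C@]23CC(=O)[C@H](C)[C@@]1(CCC(=O)COC)O3 | intermediate (not isolated)
19 | (6R,7R,10R,11R)-6,10-epoxy-16-methoxyfusicocca-2,13-diene-1,8,12-trione (8-oxo compound) | COCC1=C2C(=O)[C@@]3(C)C(=O)C=C(C(C)C)[C@]34CC(=O)[C@H](C)[C@@]2(CC1)O4 | intermediate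
20 | alterbrassicicene C, (6R,7S,8S,10R,11R)-6,10-epoxy-8-hydroxy-16-methoxyfusicocca-2,13-diene-1,12-dione | COCC1=C2C(=O)[C@@]3(C)C(=O)C=C(C(C)C)[C@]34C[C@H](O)[C@H](C)[C@@]2(CC1)O4 | target

## Step count and risks

Total step count: 11. Longest linear sequence: 9 steps (6 → 20, steps 3–11); the chain fragment 5 (steps 1–2) joins at step 6.

**Step 6.** The ketone of 10 lies between a quaternary carbon and the isopropyl-bearing carbon, and its α-hydrogen is acidic, so the basic dianion may enolise it instead of adding. The fallback replaces enolate chemistry by a Lewis-acid Mukaiyama aldol; it sets out from 8 and 5 and comes back at 13. The conjugate addition to 8 is run as in step 5, but zinc enolate 9 is quenched with Ac2O to give the enol acetate of the ring C ketone F1. Dianion 11 is quenched with Me3SiCl to give the bis(trimethylsilyl) dienol ether of 5 F2. TiCl4 in CH2Cl2 at −78 °C joins the terminal carbon of F2 to the ketone of F1 and gives, after aqueous work-up, the hydroxy diketone enol acetate F3. TsOH closes this to the spiro dihydropyranone enol acetate F4, and K2CO3 in MeOH cleaves the enol acetate to give 13.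

**Step 9.** The vinylogous ester is a weak acceptor and C6 becomes fully substituted; enolate scrambling (C9, C5) or aldol addition to C8 may compete. The fallback makes the nucleophile a doubly stabilised carbanion so the addition runs under mild, reversible conditions; it sets out from 14 and comes back at 17. Oxidative methoxycarbonylation of the terminal alkyne (PdCl2, CuCl2, NaOAc, CO, MeOH) gives the methyl alkynoate of 14 F5. Hydration (Au(PPh3)NTf2, H2O) gives the β-keto ester analogue of 15 F6. Cs2CO3 in MeCN effects the Michael addition to C6 and gives the C2-methoxycarbonyl derivative of 17 F7. Krapcho dealkoxycarbonylation (LiCl, wet DMSO, 120 °C) gives 17.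

**Step 10.** The aldol could close the other way (C4 onto C1), and acid may epimerise C7; by a rough conformational count the two C7 epimers are close in energy, so the kinetic protonation in step 9 must be preserved. The fallback fixes the olefination site with a phosphonate and closes ring A under mild base; it sets out from 14 and comes back at 19. Aerobic coupling with HP(O)(OEt)2 (CuI, Et3N, air, DMSO) gives the diethyl alkynylphosphonate of 14 F8. Hydration (Au(PPh3)NTf2, H2O) gives the β-ketophosphonate analogue of 15 F9. KOtBu in THF gives the Michael adduct, the C2-diethoxyphosphoryl derivative of 17 F10. Ozonolysis (O3, then Me2S) gives the C2-diethoxyphosphoryl derivative of 18 F11. Intramolecular Horner–Wadsworth–Emmons olefination (LiCl, DBU, MeCN) then forms the C2=C3 bond regiospecifically and gives 19.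

## Further compounds

F1 | step 6 | enol acetate of the ring C ketone, (3R,5S)-5-ethynyl-5-methyl-4-oxo-3-(propan-2-yl)cyclopent-1-en-1-yl acetate | C#C[C@@]1(C)C(OC(C)=O)=C[C@@H](C(C)C)C1=O
F2 | step 6 | bis(trimethylsilyl) dienol ether of 5, 7-(methoxymethyl)-3-methyl-2,4-bis[(trimethylsilyl)oxy]octa-1,3,7-triene | C=C(O[Si](C)(C)C)C(C)=C(O[Si](C)(C)C)CCC(=C)COC
F3 | step 6 | hydroxy diketone enol acetate (acetate analogue of 12) | C#C[C@@]1(C)C(OC(C)=O)=C[C@@H](C(C)C)[C@]1(O)CC(=O)C(C)C(=O)CCC(=C)COC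
F4 | step 6 | spiro dihydropyranone enol acetate (enol acetate of 13) | C#C[C@@]1(C)C(OC(C)=O)=C[C@@H](C(C)C)[C@]12CC(=O)C(C)=C(CCC(=C)COC)O2
F5 | step 9 | methyl alkynoate of 14 (CO2Me on the alkyne terminus) | COC(=O)C#C[C@@]1(C)C(=O)C=C(C(C)C)[C@]12CC(=O)C(C)=C(CCC(=C)COC)O2
F6 | step 9 | β-keto ester analogue of 15 (CO2Me on C2) | COC(=O)CC(=O)[C@@]1(C)C(=O)C=C(C(C)C)[C@]12CC(=O)C(C)=C(CCC(=C)COC)O2
F7 | step 9 | C2-methoxycarbonyl derivative of 17 (C2 epimers) | COC(=O)C1C(=O)[C@@]2(C)C(=O)C=C(C(C)C)[C@]23CC(=O)[C@H](C)[C@@]1(CCC(=C)COC)O3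
F8 | step 10 | diethyl alkynylphosphonate of 14 | CCOP(=O)(OCC)C#C[C@@]1(C)C(=O)C=C(C(C)C)[C@]12CC(=O)C(C)=C(CCC(=C)COC)O2
F9 | step 10 | β-ketophosphonate analogue of 15 (P(O)(OEt)2 on C2) | CCOP(=O)(OCC)CC(=O)[C@@]1(C)C(=O)C=C(C(C)C)[C@]12CC(=O)C(C)=C(CCC(=C)COC)O2
F10 | step 10 | C2-diethoxyphosphoryl derivative of 17 (C2 epimers) | CCOP(=O)(OCC)C1C(=O)[C@@]2(C)C(=O)C=C(C(C)C)[C@]23CC(=O)[C@H](C)[C@@]1(CCC(=C)COC)O3
F11 | step 10 | C2-diethoxyphosphoryl derivative of 18 (C2 epimers) | CCOP(=O)(OCC)C1C(=O)[C@@]2(C)C(=O)C=C(C(C)C)[C@]23CC(=O)[C@H](C)[C@@]1(CCC(=O)COC)O3
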